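Everything rests on cutting the C1(OH)–C7H2OH glycol back to an exocyclic C1=C7 alkene on the cyclohexene ring. In the target, O2, O3, O6 and C7 sit on one ring face and O1 sits alone on the other. Osmylation from the oxygen-free face should therefore form C1–O1 and C7–O7 and fix the tertiary carbinol C1 in a single operation. The precursor is a 1-methylene conduritol with the C6 benzoate and an O2/O3 acetonide, built from bromobenzene cis-dihydrodiol. Its bromine is kept on C4 through the key step, where it shuts down the competing ring alkene C4=C5, and is removed afterwards.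

Key step: step 6

Atom labels (used for all intermediates): C1 is the fully substituted ring carbon and C7 its CH2OH carbon. C2 is the free secondary carbinol carbon. C3 (next to C2) and C6 are the benzoyloxy carbons, and C4=C5 is the ring alkene. On is the oxygen on Cn. β is the ring face of O2, O3, O6 and C7; α is the face of O1.

Mapping from 1: the carbinol carbon remote from bromine becomes C2, the one next to C–Br becomes C3, and the C–Br carbon becomes C4.

Origin of stereocentres: C2 and C3 come from 1, C6 is set in steps 2 and 3, and C1 is set in step 6.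

Remark on the chemistry: the bromine on C4 is a removable spectator and takes no part in the key step.

Step 1
Reactants: 1 (1S,2S)-3-bromocyclohexa-3,5-diene-1,2-diol; 2 2,2-dimethoxypropane
Product: 3 (3aS,7aS)-4-bromo-2,2-dimethyl-3a,7a-dihydro-1,3-benzodioxole (O2/O3 acetonide of 1)
Conditions: 2 (3 equiv), p-TsOH·H2O (cat.), acetone, 0 °C to rt; Et3N quench; used at once
Reagents that add atoms: 2,2-dimethoxypropane, COC(C)(C)OC
Why: Acid-catalysed transketalisation of a cis-1,2-diol is fast, breaks no C–O bond at C2 or C3, and gives a diene that is carried on directly because such dienes dimerise by Diels–Alder reaction on storage.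

Step 2
Reactants: 3 bromodiene acetonide
Product: 4 4-bromo-1α,6α-epoxy-2β,3β-(isopropylidenedioxy)cyclohex-4-ene (oxirane trans to the dioxolane)
Conditions: mCPBA (1.1 equiv), CH2Cl2, 0 °C to rt
Reagents that add atoms: mCPBA, O=C(OO)c1cccc(Cl)c1
Why: Prilezhaev epoxidation picks the electron-richer, bromine-free C6=C1 alkene and, with the β face covered by the dioxolane ring, delivers oxygen to the α face, which is the established behaviour of halodiene acetonides.

Step 3
Reactants: 4 α-epoxide; 5 benzoic acid
Product: 6 6β-benzoyloxy-4-bromo-2β,3β-(isopropylidenedioxy)cyclohex-4-en-1α-ol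
Conditions: 5 (2.5 equiv), PhCO2Cs (0.3 equiv), DMF, 60 °C
Reagents that add atoms: benzoic acid, O=C(O)c1ccccc1
Why: Carboxylate SN2 opening of a vinyl oxirane: benzoate attacks the allylic, π-activated C6 rather than C1 (deactivated by the adjacent C2–O bond) in the trans-diaxial mode with inversion, so the ester ends up β and the retained epoxide oxygen becomes the α hydroxyl on C1, while the excess acid protonates the alkoxide before it can pick up the acyl group.

Step 4
Reactants: 6 hydroxy benzoate
Product: 7 6β-benzoyloxy-4-bromo-2β,3β-(isopropylidenedioxy)cyclohex-4-en-1-one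
Conditions: Dess–Martin periodinane (1.3 equiv), CH2Cl2, 0 °C to rt; short silica plug, used at once
Reagents that add atoms: none
Why: Dess–Martin oxidation runs in a weakly acidic, non-enolising medium, which matters because H6 of 7 is both α to the carbonyl and allylic, so C6 should not epimerise and benzoic acid should not be lost.

Step 5
Reactants: 7 ketone
Product: 8 6β-benzoyloxy-4-bromo-2β,3β-(isopropylidenedioxy)-1-methylenecyclohex-4-ene (4-bromo-1-methylene conduritol derivative, key-step precursor)
Conditions: Cp2Ti(μ-CH2)(μ-Cl)AlMe2 (1.1 equiv, toluene solution), THF, −40 to 0 °C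
Reagents that add atoms: Cp2Ti(μ-CH2)(μ-Cl)AlMe2, C[Al-]1(C)C[Ti+2][Cl+]1.c1cc[cH-]c1.c1cc[cH-]c1
Why: Tebbe methylenation through Cp2Ti=CH2 and an oxatitanacyclobutane is non-basic, proceeds below 0 °C and with about one equivalent takes ketones well before aryl esters, so C6, the benzoate, the acetonide and the vinyl bromide should all survive.

Step 6
Reactants: 8 4-bromo-1-methylene conduritol derivative
Product: 10 6β-benzoyloxy-4-bromo-1β-(hydroxymethyl)-2β,3β-(isopropylidenedioxy)cyclohex-4-en-1α-ol, via cyclic osmate ester 9 (not isolated)
Conditions: OsO4 (4 mol %), NMO (1.3 equiv), acetone–H2O (5:1), 0 °C to rt; aq. Na2SO3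
Reagents that add atoms: OsO4, O=[Os](=O)(=O)=O; N-methylmorpholine N-oxide (NMO), C[N+]1([O-])CCOCC1; water, O
Why: OsO4 (octavalent osmium) adds suprafacially to C1=C7 in a concerted [3+2] cycloaddition to give the hexavalent osmium glycolate 9, which water hydrolyses while NMO reoxidises the metal; the closest known reaction type is the catalytic osmylation of exocyclic methylene cyclitols anti to their allylic oxygen substituents. No ring of the product is closed, and the five-membered osmate ring is only transient. The single new stereocentre C1 is under substrate control: both allylic bonds C2–O2 and C6–O6, together with O3 and the whole dioxolane ring, lie on the β face, so the reagent should approach from the empty α face, which places O1 α and turns C7 to the β face. The step needs chemoselectivity for C1=C7 over C4=C5, and the bromine on C4 secures it by making the ring alkene trisubstituted and electron-poor, just as bromodiene acetonides are osmylated only at their halogen-free alkene. Because neither a chiral ligand nor a carbonate base is then required, no mismatched reagent control can arise and the near-neutral medium limits benzoyl migration from O6 to O7.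

Step 7
Reactants: 10 bromo diol
Product: 11 O7-tert-butyldiphenylsilyl (TBDPS) ether of 10
Conditions: TBDPSCl (1.1 equiv), imidazole (2.2 equiv), CH2Cl2, 0 °C
Reagents that add atoms: TBDPSCl, CC(C)(C)[Si](Cl)(c1ccccc1)c1ccccc1
Why: Imidazole-promoted silylation with a bulky chlorosilane takes the primary O7–H and not the tertiary O1–H, closes the O6-to-O7 acyl-shift channel early, and installs an ether that is known to outlast the aqueous acid of step 9.

Step 8
Reactants: 11 bromo silyl ether
Product: 12 6β-benzoyloxy-1β-[(tert-butyldiphenylsilyloxy)methyl]-2β,3β-(isopropylidenedioxy)cyclohex-4-en-1α-ol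
Conditions: Bu3SnH (1.5 equiv), AIBN (0.1 equiv), toluene, 85 °C
Reagents that add atoms: none
Why: Radical-chain hydrodebromination, in which the stannyl radical abstracts bromine and the σ-vinyl radical at C4 is quenched rapidly by Bu3SnH, is routine on bromoconduritol derivatives, spares esters, silyl ethers, ketals and free hydroxyls, and touches no stereocentre.

Step 9
Reactants: 12 acetonide
Product: 13 6β-benzoyloxy-1β-[(tert-butyldiphenylsilyloxy)methyl]cyclohex-4-ene-1α,2β,3β-triol
Conditions: AcOH–H2O (4:1), 50 °C
Reagents that add atoms: none
Why: Acid-catalysed ketal hydrolysis breaks only the O–CMe2 bonds, so C2 and C3 keep their configuration, and primary TBDPS ethers as well as benzoates are known to tolerate 80% acetic acid.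

Step 10
Reactants: 13 triol; 14 benzoyl chloride
Product: 15 3β,6β-dibenzoyloxy-1β-[(tert-butyldiphenylsilyloxy)methyl]cyclohex-4-ene-1α,2β-diol
Conditions: 14 (1.05 equiv), pyridine–CH2Cl2 (1:4), −40 to −20 °C
Reagents that add atoms: benzoyl chloride, O=C(Cl)c1ccccc1
Why: Kinetically controlled regioselective acylation: in the half-chair that keeps the bulky C7 arm equatorial, O3–H is pseudo-equatorial, allylic and next to an sp2 carbon, whereas O2–H is axial and adjacent to the fully substituted C1 and O1–H is tertiary, so one equivalent of acyl chloride at low temperature should go to O3.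

Step 11
Reactants: 15 silyl ether
Product: 16 (1S,2R,3R,6S)-3,6-dibenzoyloxy-1-(hydroxymethyl)cyclohex-4-ene-1,2-diol (target, CNP0212417.6)
Conditions: HF·pyridine, pyridine–THF, 0 °C to rt; pH 7 buffer work-up
Reagents that add atoms: none
Why: Fluoride-induced Si–O cleavage in a pyridine-buffered, slightly acidic medium generates no free alkoxide, which should suppress benzoyl migration from O6 to O7 or from O3 to O2.

Compound list
1 | (1S,2S)-3-bromocyclohexa-3,5-diene-1,2-diol | O[C@@H]1C(Br)=CC=C[C@@H]1O | starting material
2 | 2,2-dimethoxypropane | COC(C)(C)OC | starting material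
3 | (3aS,7aS)-4-bromo-2,2-dimethyl-3a,7a-dihydro-1,3-benzodioxole | CC1(C)O[C@H]2C=CC=C(Br)[C@H]2O1 | intermediate
4 | 4-bromo-1α,6α-epoxy-2β,3β-(isopropylidenedioxy)cyclohex-4-ene | CC1(C)O[C@H]2[C@@H]3O[C@@H]3C=C(Br)[C@H]2O1 | intermediate
5 | benzoic acid | O=C(O)c1ccccc1 | starting material
6 | 6β-benzoyloxy-4-bromo-2β,3β-(isopropylidenedioxy)cyclohex-4-en-1α-ol | O=C(O[C@H]1C=C(Br)[C@H]2OC(C)(C)O[C@H]2[C@@H]1O)c1ccccc1 | intermediate
7 | 6β-benzoyloxy-4-bromo-2β,3β-(isopropylidenedioxy)cyclohex-4-en-1-one | O=C(O[C@H]1C=C(Br)[C@H]2OC(C)(C)O[C@H]2C1=O)c1ccccc1 | intermediate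
8 | 6β-benzoyloxy-4-bromo-2β,3β-(isopropylidenedioxy)-1-methylenecyclohex-4-ene | O=C(O[C@H]1C=C(Br)[C@H]2OC(C)(C)O[C@H]2C1=C)c1ccccc1 | intermediate
9 | cyclic O1,O7-dioxoosmium glycolate (osmate ester) of 10 | O=C(O[C@H]1C=C(Br)[C@H]2OC(C)(C)O[C@H]2[C@@]13CO[Os](=O)(=O)O3)c1ccccc1 | intermediate
10 | 6β-benzoyloxy-4-bromo-1β-(hydroxymethyl)-2β,3β-(isopropylidenedioxy)cyclohex-4-en-1α-ol | O=C(O[C@H]1C=C(Br)[C@H]2OC(C)(C)O[C@H]2[C@@]1(O)CO)c1ccccc1 | intermediate
11 | O7-TBDPS ether of 10 | O=C(O[C@H]1C=C(Br)[C@H]2OC(C)(C)O[C@H]2[C@@]1(O)CO[Si](c1ccccc1)(c1ccccc1)C(C)(C)C)c1ccccc1 | intermediate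
12 | 6β-benzoyloxy-1β-[(tert-butyldiphenylsilyloxy)methyl]-2β,3β-(isopropylidenedioxy)cyclohex-4-en-1α-ol | O=C(O[C@H]1C=C[C@H]2OC(C)(C)O[C@H]2[C@@]1(O)CO[Si](c1ccccc1)(c1ccccc1)C(C)(C)C)c1ccccc1 | intermediate
13 | 6β-benzoyloxy-1β-[(tert-butyldiphenylsilyloxy)methyl]cyclohex-4-ene-1α,2β,3β-triol | O=C(O[C@H]1C=C[C@@H](O)[C@@H](O)[C@@]1(O)CO[Si](c1ccccc1)(c1ccccc1)C(C)(C)C)c1ccccc1 | intermediate
14 | benzoyl chloride | O=C(Cl)c1ccccc1 | starting material
15 | 3β,6β-dibenzoyloxy-1β-[(tert-butyldiphenylsilyloxy)methyl]cyclohex-4-ene-1α,2β-diol | O=C(O[C@H]1C=C[C@@H](OC(=O)c2ccccc2)[C@@H](O)[C@@]1(O)CO[Si](c1ccccc1)(c1ccccc1)C(C)(C)C)c1ccccc1 | intermediate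
16 | (1S,2R,3R,6S)-3,6-dibenzoyloxy-1-(hydroxymethyl)cyclohex-4-ene-1,2-diol | O=C(O[C@H]1C=C[C@@H](OC(=O)c2ccccc2)[C@@H](O)[C@@]1(O)CO)c1ccccc1 | target

Total step count: 11. Longest linear sequence: 11 steps (1 to 16).

Steps most likely to fail

Step 6.
- **What may go wrong:** Turnover may be sluggish at an alkene flanked by two oxygenated carbons. The higher temperature then needed could erode the α-face preference. The benzoyl group could also drift from O6 to the newly freed O7 in the amine-containing medium.
- **Fallback:** This sets out from 8 and splits glycol formation into two separate events. Dimethyldioxirane in acetone at 0 °C should epoxidise C1=C7 from the same open α face, the vinyl bromide being too electron-poor to compete, to give the spiro-epoxide F2. Water with catalytic HClO4 in THF at 0 °C should then open it at the unhindered primary C7, because positive charge at C1 is disfavoured by the two adjacent C–O bonds. The C1–O1 bond made in the epoxidation is therefore never broken. The sequence comes back to the route at 10.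

Step 5.
- **What may go wrong:** The aluminium Lewis acid may promote enolisation of the ketone towards C6, followed by loss of benzoic acid and aromatisation. Further methylenation at the ester carbonyl is also possible.
- **Fallback:** This sets out from 7 and uses a two-stage Peterson olefination. Me3SiCH2MgCl premixed with anhydrous CeCl3 in THF at −78 °C is weakly basic and strongly carbonyl-seeking, and should add to the ketone from the α face. An AcOH quench at −78 °C, applied before the tertiary alkoxide can take up the neighbouring benzoyl group, should give the β-hydroxysilane F1. HF·pyridine in MeCN at 0 °C should then trigger elimination, and the sequence comes back to the route at 8.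

Step 10.
- **What may go wrong:** Discrimination between O2–H and O3–H may be incomplete, double acylation may occur, or the acyl group may shift between the two cis oxygens.
- **Fallback:** This sets out from 13 and replaces kinetic discrimination of free hydroxyls by template-directed acylation. Bu2SnO in toluene at reflux with removal of water should engage the only cis-vicinal diol to give the O2,O3-dibutylstannylene acetal F3. One equivalent of 14 at 0 °C should then be delivered to the equatorial oxygen of the tin acetal, O3, as is usual for cis-diols on six-membered rings. The sequence comes back to the route at 15.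

Further compounds
F1 | step 5 | 6β-benzoyloxy-4-bromo-2β,3β-(isopropylidenedioxy)-1α-[(trimethylsilyl)methyl]cyclohex-4-en-1β-ol | O=C(O[C@H]1C=C(Br)[C@H]2OC(C)(C)O[C@H]2[C@]1(O)C[Si](C)(C)C)c1ccccc1
F2 | step 6 | spiro-epoxide of 8 with O1 on the α face and C7 on the β face | O=C(O[C@H]1C=C(Br)[C@H]2OC(C)(C)O[C@H]2[C@@]13CO3)c1ccccc1
F3 | step 10 | O2,O3-dibutylstannylene acetal of 13 | O=C(O[C@H]1C=C[C@H]2O[Sn](CCCC)(CCCC)O[C@H]2[C@@]1(O)CO[Si](c1ccccc1)(c1ccccc1)C(C)(C)C)c1ccccc1
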